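**Retrosynthetic overview**
- Target: (2S)-16-(4-methyl-5-oxo-2,5-dihydrofuran-3-yl)hexadecan-2-yl acetate, C23H40O4, with one stereocentre, (S). The ring C=C comes from dehydration of a β-hydroxy-γ-lactone; the acetate is put on the free (S)-carbinol just before that.
- Key C–C bond (ring C3–C4): intermolecular aldol addition of the lithium enolate of ethyl propanoate to a long-chain 1-silyloxy-2-ketone. The only ring, the butenolide, is then closed by desilylation and lactonisation.
- The silyloxy ketone comes from a terminal alkene by dihydroxylation, selective primary silylation and oxidation.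
- The C18 alkenol comes from (S)-propylene oxide, which supplies the stereocentre, and a C15 alkenyl Grignard reagent. The C15 chloride comes from 11-bromoundec-1-ene and 1-bromo-4-chlorobutane by copper-catalysed coupling.

Note: centres that are destroyed later (C2 of 9 and 10; the two ring centres of 14 to 18) are carried as diastereomer mixtures.

**Route**

Step 1
Reactants: 1 11-bromoundec-1-ene; 2 1-bromo-4-chlorobutane
Product: 4 15-chloropentadec-1-ene, via undec-10-enylmagnesium bromide 3 (not isolated)
Conditions: Mg, THF, 40 °C; then 2 (1.5 equiv), Li2CuCl4 (3 mol%), THF, −10 to 0 °C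
Reagents that add atoms: none
Why: Kochi-type copper-catalysed Grignard cross-coupling, in which the primary C–Br bond of 2 reacts far faster than its C–Cl bond, so the chain grows by four carbons and keeps a chloride handle.

Step 2
Reactants: 4 15-chloropentadec-1-ene; 5 (S)-propylene oxide [(2S)-2-methyloxirane]
Product: 7 (2S)-octadec-17-en-2-ol, via pentadec-14-enylmagnesium chloride 6 (not isolated)
Conditions: Mg, THF, reflux; then CuBr·SMe2 (10 mol%), 5 (1.3 equiv), THF, −30 to 0 °C; 1 M HCl work-up
Reagents that add atoms: none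
Why: Copper-catalysed SN2 opening of the epoxide at its unsubstituted CH2, so the C–O stereocentre of 5 is untouched and becomes the (S)-carbinol of 7.

Step 3
Reactants: 7 (2S)-octadec-17-en-2-ol
Product: 8 tert-butyldimethyl{[(2S)-octadec-17-en-2-yl]oxy}silane
Conditions: TBSCl, imidazole, DMF, rt
Reagents that add atoms: TBSCl, CC(C)(C)[Si](C)(C)Cl
Why: Standard silyl ether protection of the secondary alcohol for the oxidation and enolate steps; only the O–H bond reacts, so the stereocentre is unchanged.

Step 4
Reactants: 8 tert-butyldimethyl{[(2S)-octadec-17-en-2-yl]oxy}silane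
Product: 9 (17S)-17-[(tert-butyldimethylsilyl)oxy]octadecane-1,2-diol (both C2 epimers)
Conditions: OsO4 (2 mol%), NMO (1.5 equiv), THF/t-BuOH/H2O, rt
Reagents that add atoms: OsO4, O=[Os](=O)(=O)=O (delivers the two O atoms); NMO, C[N+]1([O-])CCOCC1 and water, O (replenish them)
Why: Upjohn dihydroxylation of the terminal alkene; the new carbinol centre forms unselectively, which is harmless because it is oxidised to the ketone in step 6.

Step 5
Reactants: 9 (17S)-17-[(tert-butyldimethylsilyl)oxy]octadecane-1,2-diol
Product: 10 (17S)-1,17-bis[(tert-butyldimethylsilyl)oxy]octadecan-2-ol (both C2 epimers)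
Conditions: TBSCl (1.05 equiv), imidazole, CH2Cl2, 0 °C
Reagents that add atoms: TBSCl, CC(C)(C)[Si](C)(C)Cl
Why: Sterically controlled monosilylation, the primary hydroxyl reacting much faster with the bulky silyl chloride than the secondary one.

Step 6
Reactants: 10 (17S)-1,17-bis[(tert-butyldimethylsilyl)oxy]octadecan-2-ol
Product: 11 (17S)-1,17-bis[(tert-butyldimethylsilyl)oxy]octadecan-2-one
Conditions: Dess–Martin periodinane, CH2Cl2, 0 °C to rt
Reagents that add atoms: none
Why: Dess–Martin oxidation of the secondary alcohol to the ketone under mild conditions that leave both silyl ethers and the remote stereocentre alone.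

Step 7
Reactants: 11 (17S)-1,17-bis[(tert-butyldimethylsilyl)oxy]octadecan-2-one; 12 ethyl propanoate
Product: 14 ethyl (18S)-18-[(tert-butyldimethylsilyl)oxy]-3-{[(tert-butyldimethylsilyl)oxy]methyl}-3-hydroxy-2-methylnonadecanoate (diastereomer mixture at C2 and C3), via lithium enolate of ethyl propanoate 13 (not isolated)
Conditions: 12 (1.5 equiv), LiN(iPr)2 (LDA, 1.4 equiv), THF, −78 °C; then 11, −78 °C; AcOH quench at −78 °C
Reagents that add atoms: none
Why: Intermolecular aldol addition of a preformed lithium ester enolate to the ketone, which at −78 °C is faster than proton transfer, with a cold acidic quench to prevent retro-aldol; the two new centres form unselectively and are erased in step 10.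

Step 8
Reactants: 14 ethyl (18S)-18-[(tert-butyldimethylsilyl)oxy]-3-{[(tert-butyldimethylsilyl)oxy]methyl}-3-hydroxy-2-methylnonadecanoate
Product: 16 4-hydroxy-4-[(15S)-15-hydroxyhexadecyl]-3-methyloxolan-2-one (ring diastereomer mixture), via triol ethyl ester 15 (not isolated)
Conditions: HF (48% aq.), MeCN/THF, 0 °C to rt; then p-TsOH (cat.), CH2Cl2, rt
Reagents that add atoms: none
Why: Acidic fluoride desilylation of both silyl ethers followed by acid-catalysed lactonisation to the five-membered ring, favoured by the quaternary carbinol; the (S)-carbinol does not ionise under these conditions and keeps its configuration.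

Step 9
Reactants: 16 4-hydroxy-4-[(15S)-15-hydroxyhexadecyl]-3-methyloxolan-2-one
Product: 17 (2S)-16-(3-hydroxy-4-methyl-5-oxooxolan-3-yl)hexadecan-2-yl acetate (ring diastereomer mixture)
Conditions: Ac2O (1.5 equiv), pyridine, DMAP (cat.), CH2Cl2, 0 °C to rt
Reagents that add atoms: acetic anhydride, CC(=O)OC(C)=O
Why: DMAP-catalysed acylation of the secondary alcohol with retention (only the O–H bond is broken), while the hindered tertiary hydroxyl reacts far more slowly.

Step 10
Reactants: 17 (2S)-16-(3-hydroxy-4-methyl-5-oxooxolan-3-yl)hexadecan-2-yl acetate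
Product: 19 (2S)-16-(4-methyl-5-oxo-2,5-dihydrofuran-3-yl)hexadecan-2-yl acetate, via tertiary mesylate 18 (not isolated)
Conditions: MsCl, Et3N, CH2Cl2, 0 °C; then DBU, rt
Reagents that add atoms: none
Why: Mesylation of the tertiary alcohol and DBU-induced E1cB elimination through the lactone enolate give the conjugated tetrasubstituted butenolide, the thermodynamically preferred alkene isomer; the acetate and its stereocentre are inert here.

**Compound list**
1 | 11-bromoundec-1-ene | C=CCCCCCCCCCBr | starting material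
2 | 1-bromo-4-chlorobutane | ClCCCCBr | starting material
3 | undec-10-enylmagnesium bromide | C=CCCCCCCCCC[Mg]Br | intermediate (not isolated)
4 | 15-chloropentadec-1-ene | C=CCCCCCCCCCCCCCCl | intermediate
5 | (S)-propylene oxide, (2S)-2-methyloxirane | C[C@H]1CO1 | starting material
6 | pentadec-14-enylmagnesium chloride | C=CCCCCCCCCCCCCC[Mg]Cl | intermediate (not isolated)
7 | (2S)-octadec-17-en-2-ol | C[C@H](O)CCCCCCCCCCCCCCC=C | intermediate
8 | tert-butyldimethyl{[(2S)-octadec-17-en-2-yl]oxy}silane | C[C@H](O[Si](C)(C)C(C)(C)C)CCCCCCCCCCCCCCC=C | intermediate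
9 | (17S)-17-[(tert-butyldimethylsilyl)oxy]octadecane-1,2-diol, both C2 epimers | C[C@H](O[Si](C)(C)C(C)(C)C)CCCCCCCCCCCCCCC(O)CO | intermediate
10 | (17S)-1,17-bis[(tert-butyldimethylsilyl)oxy]octadecan-2-ol, both C2 epimers | C[C@H](O[Si](C)(C)C(C)(C)C)CCCCCCCCCCCCCCC(O)CO[Si](C)(C)C(C)(C)C | intermediate
11 | (17S)-1,17-bis[(tert-butyldimethylsilyl)oxy]octadecan-2-one | C[C@H](O[Si](C)(C)C(C)(C)C)CCCCCCCCCCCCCCC(=O)CO[Si](C)(C)C(C)(C)C | intermediate
12 | ethyl propanoate | CCC(=O)OCC | starting material
13 | lithium 1-ethoxyprop-1-en-1-olate (lithium enolate of ethyl propanoate) | CC=C(OCC)O[Li] | intermediate (not isolated)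
14 | ethyl (18S)-18-[(tert-butyldimethylsilyl)oxy]-3-{[(tert-butyldimethylsilyl)oxy]methyl}-3-hydroxy-2-methylnonadecanoate, diastereomer mixture at C2 and C3 | CCOC(=O)C(C)C(O)(CO[Si](C)(C)C(C)(C)C)CCCCCCCCCCCCCC[C@H](C)O[Si](C)(C)C(C)(C)C | intermediate
15 | ethyl (18S)-3,18-dihydroxy-3-(hydroxymethyl)-2-methylnonadecanoate | CCOC(=O)C(C)C(O)(CO)CCCCCCCCCCCCCC[C@H](C)O | intermediate (not isolated)
16 | 4-hydroxy-4-[(15S)-15-hydroxyhexadecyl]-3-methyloxolan-2-one, ring diastereomer mixture | CC1C(=O)OCC1(O)CCCCCCCCCCCCCC[C@H](C)O | intermediate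
17 | (2S)-16-(3-hydroxy-4-methyl-5-oxooxolan-3-yl)hexadecan-2-yl acetate, ring diastereomer mixture | CC1C(=O)OCC1(O)CCCCCCCCCCCCCC[C@H](C)OC(C)=O | intermediate
18 | (2S)-16-{3-[(methanesulfonyl)oxy]-4-methyl-5-oxooxolan-3-yl}hexadecan-2-yl acetate | CC1C(=O)OCC1(OS(C)(=O)=O)CCCCCCCCCCCCCC[C@H](C)OC(C)=O | intermediate (not isolated)
19 | (2S)-16-(4-methyl-5-oxo-2,5-dihydrofuran-3-yl)hexadecan-2-yl acetate | CC(=O)O[C@@H](C)CCCCCCCCCCCCCCC1=C(C)C(=O)OC1 | target

**Totals**
Total steps: 10. Longest linear sequence: 10 steps (1 to 19); 2, 5 and 12 enter as purchased reagents.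

**Three steps most likely to fail, with fallbacks**

Step 1. Risk: Wurtz homocoupling while making 3 and some attack at the C–Cl end of 2 give hydrocarbon and diene by-products that are hard to separate from 4. The fallback sets out from 1 (as its Grignard reagent 3) and 5, and comes back at 8. It builds the chain outward from the stereocentre, so no bromide/chloride selectivity and no long-chain chloride Grignard reagent are needed. Reagent 3 opens 5 (CuBr·SMe2 cat., THF, −30 °C) to give (2S)-tetradec-13-en-2-ol F1. Silylation (TBSCl, imidazole, DMF) gives tert-butyldimethyl{[(2S)-tetradec-13-en-2-yl]oxy}silane F2. Hydroboration–oxidation (9-BBN, THF; then NaOH, H2O2) gives (13S)-13-[(tert-butyldimethylsilyl)oxy]tetradecan-1-ol F3. Tosylation (TsCl, pyridine, 0 °C) gives (13S)-13-[(tert-butyldimethylsilyl)oxy]tetradecyl 4-methylbenzenesulfonate F4. Coupling of F4 with but-3-enylmagnesium bromide (Li2CuCl4 cat., THF, −10 °C) gives 8.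

Step 7. Risk: ketone 11 is enolisable on both sides, so proton transfer to the basic lithium enolate, or retro-aldol on warming, returns starting ketone. The fallback sets out from 11 and comes back at 14. It makes the same bond with a non-basic zinc enolate generated by metal insertion instead of deprotonation (Reformatsky reaction). Zn dust (TMSCl-activated) and ethyl 2-bromopropanoate in THF at 40 °C give ethyl 2-(bromozincio)propanoate F5, which adds to the ketone of 11; cold 1 M HCl work-up gives 14.

Step 10. Risk: incomplete mesylation of the hindered tertiary alcohol, or elimination toward C5 or into the side chain that does not fully converge on the conjugated isomer. The fallback sets out from 9 and comes back at 19. It closes the ring by an intramolecular Horner–Wadsworth–Emmons olefination, so no tertiary alcohol is ever formed. Selective esterification of the primary hydroxyl of 9 with 2-(diethoxyphosphoryl)propanoic acid (EDC·HCl, DMAP cat., CH2Cl2, 0 °C) gives (17S)-17-[(tert-butyldimethylsilyl)oxy]-2-hydroxyoctadecyl 2-(diethoxyphosphoryl)propanoate F6. Dess–Martin oxidation gives (17S)-17-[(tert-butyldimethylsilyl)oxy]-2-oxooctadecyl 2-(diethoxyphosphoryl)propanoate F7. LiCl and DBU in MeCN at rt give 4-{(15S)-15-[(tert-butyldimethylsilyl)oxy]hexadecyl}-3-methylfuran-2(5H)-one F8. HF (48% aq.) in MeCN gives 4-[(15S)-15-hydroxyhexadecyl]-3-methylfuran-2(5H)-one F9. Acetylation (Ac2O, pyridine, DMAP cat.) gives 19.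

**Further compounds**
F1 | step 1 | (2S)-tetradec-13-en-2-ol | C[C@H](O)CCCCCCCCCCC=C
F2 | step 1 | tert-butyldimethyl{[(2S)-tetradec-13-en-2-yl]oxy}silane | C[C@H](O[Si](C)(C)C(C)(C)C)CCCCCCCCCCC=C
F3 | step 1 | (13S)-13-[(tert-butyldimethylsilyl)oxy]tetradecan-1-ol | C[C@H](O[Si](C)(C)C(C)(C)C)CCCCCCCCCCCCO
F4 | step 1 | (13S)-13-[(tert-butyldimethylsilyl)oxy]tetradecyl 4-methylbenzenesulfonate | C[C@H](O[Si](C)(C)C(C)(C)C)CCCCCCCCCCCCOS(=O)(=O)c1ccc(C)cc1
F5 | step 7 | ethyl 2-(bromozincio)propanoate | CCOC(=O)C(C)[Zn]Br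
F6 | step 10 | (17S)-17-[(tert-butyldimethylsilyl)oxy]-2-hydroxyoctadecyl 2-(diethoxyphosphoryl)propanoate | C[C@H](O[Si](C)(C)C(C)(C)C)CCCCCCCCCCCCCCC(O)COC(=O)C(C)P(=O)(OCC)OCC
F7 | step 10 | (17S)-17-[(tert-butyldimethylsilyl)oxy]-2-oxooctadecyl 2-(diethoxyphosphoryl)propanoate | C[C@H](O[Si](C)(C)C(C)(C)C)CCCCCCCCCCCCCCC(=O)COC(=O)C(C)P(=O)(OCC)OCC
F8 | step 10 | 4-{(15S)-15-[(tert-butyldimethylsilyl)oxy]hexadecyl}-3-methylfuran-2(5H)-one | C[C@H](O[Si](C)(C)C(C)(C)C)CCCCCCCCCCCCCCC1=C(C)C(=O)OC1
F9 | step 10 | 4-[(15S)-15-hydroxyhexadecyl]-3-methylfuran-2(5H)-one | C[C@H](O)CCCCCCCCCCCCCCC1=C(C)C(=O)OC1
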